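## Structural features

Cladonaphchrom A is a chroman (O1, C2, C3, C4, C4a, C8a fused to the benzo ring C4a–C8a) with a free phenol at C5. The ring-fusion carbon C4a therefore lies between C8a–O1 and C5–OH and is the 2-position of a resorcinol. C4 is a diarylmethine stereocentre (S) bonded to C1′ of a 4,5-dimethoxynaphthalene. C2 (R) carries the methyl group and O1; the two stereocentres are separated only by the C3 methylene and are trans. The fragile points are the electron-rich peri-dimethoxynaphthalene (easily oxidized, and nucleophilic above all at C8′, which is para to a methoxy group and peri to C1′), the free phenol and the doubly benzylic C4–H. The real difficulty is twofold: a C–C bond must be made to the resorcinol carbon flanked by both oxygens, where a resorcinol itself does not react, and the congested C4 centre must be set in absolute terms and then relayed to C2. The key step exploits the fact that in cyclohexane-1,3-dione the central carbon (future C4a) is the only nucleophilic carbon and one enol oxygen (future O1) is placed to close the pyran ring. The carbocycle C4a/C5/C6/C7/C8/C8a is aromatized afterwards. Peri strain with the C5 oxygen holds the C4 aryl group pseudoaxial, so a group that enters C2 last is directed trans to it.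

## Logic of the disconnections

15 ⇒ 13. The C2–CH3 bond is cut. C2 is an acetal-level carbon next to O1, so methyl can be the last group to enter, through oxocarbenium ion 14, and its configuration is relayed from C4. One stereocentre disappears and the precursor may be an epimer mixture at C2. The forward step must ionize only the exocyclic C2–O bond, add methyl anti to the pseudoaxial aryl group, and tolerate the phenol and the naphthalene.

13 ⇒ 9. No skeletal bond is cut; the phenol ring is taken back by one unsaturation (C6/C7) to a cyclic vinylogous ester. This turns a resorcinol, whose 2-position cannot be addressed, into a derivative of a 1,3-dione, whose central carbon can. The forward dehydrogenation must be non-acidic (acetal at C2), must spare the naphthalene, and must not touch C4.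

9 ⇒ 8. The C2–OMe bond is exchanged for C2–OH. The lactol would not survive enolate chemistry, the methyl acetal does, and it is also the leaving group of the last step. The forward step needs acid mild enough to leave the vinylogous ester closed.

8 ⇒ 5 + 6 (through 7). The C4–C4a and O1–C2 bonds are cut. This removes the pyran ring, two bonds and the C4 stereocentre in one operation and leaves an achiral enal and a commodity dione. The forward step needs enantioface selection at C4, 1,4- rather than 1,2-addition, C- rather than O-attack by 6, and a single enal geometry.

5 ⇒ 3 + 4. The C3=C4 double bond of the enal is cut (chroman numbering). This is a two-carbon homologation of an aryl aldehyde. The forward step needs E geometry and must stop after one homologation.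

3 ⇒ 1. The C1′–CHO bond (future C1′–C4) is cut, which leads to a symmetrical commercial arene. The forward formylation must go para to one methoxy group and stop after one substitution.

## Other disconnections considered

Alternative 1: The cut is at C2–C3 and C4–C4a of an open chain; no ring is closed.
- Forward key step: an acetyl radical, released by photocatalytic decarboxylation of 2-oxopropanoic acid A3, would add to the vinyl terminus of 4-ethenyl-1,8-dimethoxynaphthalene A1. The naphthylic radical would be captured by a chiral nickel complex (NiBr2·dme with a chiral bis(oxazoline)) that has taken up 2-iodo-1,3-bis(methoxymethoxy)benzene A2. Reductive elimination would give ketone A4 with C4 set by the ligand.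
- In its favour: it is convergent. Both arenes are already at their final oxidation level, so no ring has to be dehydrogenated later; on this point it is better than the chosen plan. The position of iodine fixes the attachment between the two oxygens, which equals the automatic regiochemistry of 6. The methyl group arrives inside the acetyl unit.
- Against it here: the aryl iodide is electron-rich and di-ortho-substituted and the radical is peri-hindered, so the most congested bond of the molecule must form by C(sp3)–C(sp2) reductive elimination. Direct acyl–aryl coupling and simple hydroacylation of A1 are likely competitors.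
- Comparison, mechanism: radical capture at nickel is a less predictable stereo-determining event than face shielding of an iminium ion.
- Comparison, structure: C2 would be set after A4 by a reagent-controlled ketone reduction, removal of both acetal protecting groups and an invertive Mitsunobu closure of O1–C2. This gives independent control of C2, which is equal or better than the substrate relay when both diastereomers are wanted.
- Comparison, step economy: about eight steps with a longest line of six, against six and six.

Alternative 2: The cut removes C1′–C8a′ and C4′–C4a′ of the naphthalene, so that ring A (C1′–C4′) is made last.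
- Forward key step: iodine–lithium exchange on 2-iodo-3-methoxyphenyl triflate A5 with n-BuLi and loss of triflate would release the aryne. The vinylketene silyl acetal A6, which already carries the finished chroman, would trap it in a [4+2] cycloaddition. Loss of methanol and of the silyl group would aromatize the new ring to naphthol A7. O-Methylation and hydrogenolysis of the benzyl ether would finish.
- In its favour: the polarity is matched, since the nucleophilic diene terminus C4′ bonds to the aryne carbon remote from the methoxy group, which places the new hydroxyl peri to it. The two naphthalene oxygens are differentiated, which is better than the chosen plan if congeners with a free naphthol are wanted. The oxidation-sensitive dimethoxynaphthalene exists only in the last two steps, also better. Two steps follow the key step instead of three.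
- Against it here: the cycloaddition creates no stereocentre. The C4–C4a bond at the resorcinol 2-position, both stereocentres and their trans relationship must all be present in A6. The hard problems are thus moved into a long fragment synthesis, and a valuable chiral fragment meets an aryne and an alkyllithium late.
- Comparison: on mechanism the pericyclic step is as trustworthy as the iminium step (equal). On structure it solves the easy part. On step economy it is clearly worse.

Alternative 3: The cut is at C3–C4 and O1–C2; the pyran ring comes from a hetero-Diels–Alder reaction of an ortho-quinone methide.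
- Forward key step: a chiral phosphoric acid would dehydrate triol A8 to ortho-quinone methide A10, which would add ethoxyethene A9 across C4 and O1 to give the cis acetal A11. The acetal methylation of step 6 would then complete the synthesis.
- In its favour: it is the shortest plan (A8 in three to four steps, then two more), better than the chosen plan. Both arenes are final, so no dehydrogenation is needed, also better. The C4–C4a bond comes with a 2,6-dioxygenated benzaldehyde, equal to the regiochemistry of 6. The remaining phenol offers the acid a second hydrogen-bond contact. A11 is the ethyl analogue of 13, so the end game and its risks are identical (equal).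
- Against it here: A9 has no hydrogen-bond donor to organize with the catalyst and is acid-sensitive (oligomerization, mixed acetals with the hydroxyl groups of A8). The cation derived from A10 is a diarylmethyl cation strongly stabilized by the methoxynaphthalene. A stepwise path outside the chiral ion pair and a racemic background reaction therefore threaten the configuration at C4, on which everything else depends.
- Comparison: the chosen plan spends one or two more steps, mainly on the dehydrogenation, to set C4 by a catalytic step with a secure facial model and close precedent for this nucleophile class.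

Key step: step 3

## Steps

Assumptions:
- C2 of 8, 9 and 13 is carried as a mixture of epimers, because both converge on the planar ion 14 in the last step.
- 7 is written as its enol, in which the C4 descriptor is S as in 8 and in the target (C4a outranks C1′ at every stage). The diketo tautomer would change letter without any change in geometry.

Step 1
Reactants: 1 1,8-dimethoxynaphthalene
Product: 3 4,5-dimethoxynaphthalene-1-carbaldehyde, via aryl iminium salt 2 (not isolated)
Conditions: POCl3, DMF, 0 °C to 80 °C; then aq. NaOAc
Reagents that add atoms: N,N-dimethylformamide, CN(C)C=O; water, O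
Why: Vilsmeier–Haack formylation; the chloroiminium electrophile attacks C4, the α-position para to a methoxy group, and hydrolysis of 2 releases the aldehyde. The formyl group deactivates the ring system against a second substitution.

Step 2
Reactants: 3 4,5-dimethoxynaphthalene-1-carbaldehyde; 4 (triphenylphosphoranylidene)acetaldehyde
Product: 5 (2E)-3-(4,5-dimethoxynaphthalen-1-yl)prop-2-enal
Conditions: 4 (1.05 equiv), toluene, 90 °C
Reagents that add atoms: none
Why: Wittig olefination with a formyl-stabilized ylide, which should give the (E)-enal. Only a small excess of 4 is used so that the product enal is not homologated a second time.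

Step 3
Reactants: 5 (2E)-3-(4,5-dimethoxynaphthalen-1-yl)prop-2-enal; 6 cyclohexane-1,3-dione
Product: 8 (4S)-4-(4,5-dimethoxynaphthalen-1-yl)-2-hydroxy-2,3,4,6,7,8-hexahydro-5H-chromen-5-one (lactol; both C2 epimers), via open-chain Michael adduct 7 (not isolated)
Conditions: (S)-2-{bis[3,5-bis(trifluoromethyl)phenyl](trimethylsilyloxy)methyl}pyrrolidine (10 mol %), 6 (1.2 equiv), CH2Cl2, 0 °C to rt
Reagents that add atoms: none
Why: The secondary amine condenses with 5 to an (E,E)-configured s-trans iminium ion whose LUMO-lowered β-carbon (future C4) is attacked by the enol of 6 through its central carbon (future C4a); hydrolysis of the resulting enamine returns the catalyst and gives 7. In 7 the enol oxygen (future O1) adds to the aldehyde carbon (future C2) in a reversible polar 6-exo-trig hemiacetalization, which closes the dihydropyran ring as lactol 8. The closest known reaction type is the diarylprolinol-silyl-ether-catalysed Michael addition/hemiacetalization of cyclic 1,3-diones with enals (iminium catalysis). C4 is controlled by the catalyst: in the (S)-pyrrolidine the C(Ar)2OSiMe3 group covers the Re face of the β-carbon, so the dione should add to the Si face, and with the priorities C4a > C1′ > C3 > H this is 4S; C2 of the lactol is left uncontrolled on purpose. The step needs 1,4- over 1,2-addition and C- over O-attack, secured by iminium activation and by the fact that the central carbon of 6 is its only nucleophilic carbon. It needs a single iminium geometry, secured by the (E)-enal from step 2. It must also avoid retro-Michael erosion, which low temperature and the removal of 7 as lactol should limit. The donor-substituted naphthyl group slows the addition, so the more electrophilic bis(trifluoromethyl)aryl catalyst is chosen and 6 itself serves as the acid co-catalyst.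

Step 4
Reactants: 8 (4S)-4-(4,5-dimethoxynaphthalen-1-yl)-2-hydroxy-2,3,4,6,7,8-hexahydro-5H-chromen-5-one
Product: 9 (4S)-4-(4,5-dimethoxynaphthalen-1-yl)-2-methoxy-2,3,4,6,7,8-hexahydro-5H-chromen-5-one (both C2 epimers)
Conditions: MeOH, PPTS (10 mol %), rt
Reagents that add atoms: methanol, CO
Why: Acid-catalysed lactol-to-methyl-acetal exchange (Fischer-type acetalization) in methanol. The weak pyridinium acid should neither open the vinylogous ester nor dehydrate the lactol, and C4 is not involved.

Step 5
Reactants: 9 (4S)-4-(4,5-dimethoxynaphthalen-1-yl)-2-methoxy-2,3,4,6,7,8-hexahydro-5H-chromen-5-one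
Product: 13 (4S)-4-(4,5-dimethoxynaphthalen-1-yl)-2-methoxy-3,4-dihydro-2H-chromen-5-ol (both C2 epimers), via α′-phenylselanyl ketone 10 (not isolated), via selenoxide 11 (not isolated), via cross-conjugated dienone 12 (not isolated)
Conditions: LiN(i-Pr)2 (1.2 equiv), THF, −78 °C; PhSeCl, −78 °C; then pyridine, 30% aq. H2O2, 0 °C to rt
Reagents that add atoms: none
Why: Kinetic α′-enolization of the cyclic vinylogous ester at C6, enolate selenenylation, oxidation at selenium and selenoxide syn-elimination toward C7 should give dienone 12, which is the keto tautomer of the phenol and enolizes to 13. The basic and then buffered conditions spare the acetal, and C4–H is cross-conjugated and not enolizable, so the stereocentre is not at risk.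

Step 6
Reactants: 13 (4S)-4-(4,5-dimethoxynaphthalen-1-yl)-2-methoxy-3,4-dihydro-2H-chromen-5-ol
Product: 15 (2R,4S)-4-(4,5-dimethoxynaphthalen-1-yl)-2-methyl-3,4-dihydro-2H-chromen-5-ol (cladonaphchrom A), via chromanyl oxocarbenium ion 14 (not isolated)
Conditions: AlMe3 (4 equiv), CH2Cl2, −78 °C; TMSOTf (1.5 equiv), −78 to −20 °C; then MeOH, 1 M HCl
Reagents that add atoms: trimethylaluminium, C[Al](C)C
Why: Lewis-acid-promoted substitution of a cyclic acetal by an organoaluminium nucleophile (C-glycosylation type): AlMe3 first caps the phenol as ArOAlMe2, TMSOTf ionizes the exocyclic C2–OMe bond to 14, and a methyl group is transferred from aluminium. In the half-chair of 14 the C4 naphthyl group is pseudoaxial to avoid peri strain with the C5 oxygen, so methyl should add to the opposite face of C2 and give the 2,4-trans (2R) isomer, which is also the more stable one (methyl equatorial).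

## Compound list

1 | 1,8-dimethoxynaphthalene | COc1cccc2cccc(OC)c12 | starting material
2 | N-[(4,5-dimethoxynaphthalen-1-yl)methylidene]-N-methylmethanaminium dichlorophosphate | COc1cccc2c(C=[N+](C)C)ccc(OC)c12.[O-]P(=O)(Cl)Cl | intermediate (not isolated)
3 | 4,5-dimethoxynaphthalene-1-carbaldehyde | COc1cccc2c(C=O)ccc(OC)c12 | intermediate
4 | (triphenylphosphoranylidene)acetaldehyde | O=CC=P(c1ccccc1)(c1ccccc1)c1ccccc1 | starting material
5 | (2E)-3-(4,5-dimethoxynaphthalen-1-yl)prop-2-enal | COc1cccc2c(/C=C/C=O)ccc(OC)c12 | intermediate
6 | cyclohexane-1,3-dione | O=C1CCCC(=O)C1 | starting material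
7 | 3-hydroxy-2-[(1S)-1-(4,5-dimethoxynaphthalen-1-yl)-3-oxopropyl]cyclohex-2-en-1-one (enol form of the Michael adduct) | COc1cccc2c([C@H](CC=O)C3=C(O)CCCC3=O)ccc(OC)c12 | intermediate (not isolated)
8 | (4S)-4-(4,5-dimethoxynaphthalen-1-yl)-2-hydroxy-2,3,4,6,7,8-hexahydro-5H-chromen-5-one (both C2 epimers) | COc1cccc2c([C@@H]3CC(O)OC4=C3C(=O)CCC4)ccc(OC)c12 | intermediate
9 | (4S)-4-(4,5-dimethoxynaphthalen-1-yl)-2-methoxy-2,3,4,6,7,8-hexahydro-5H-chromen-5-one (both C2 epimers) | COc1cccc2c([C@@H]3CC(OC)OC4=C3C(=O)CCC4)ccc(OC)c12 | intermediate
10 | (4S)-4-(4,5-dimethoxynaphthalen-1-yl)-2-methoxy-6-(phenylselanyl)-2,3,4,6,7,8-hexahydro-5H-chromen-5-one (epimers at C2 and C6) | COc1cccc2c([C@@H]3CC(OC)OC4=C3C(=O)C([Se]c5ccccc5)CC4)ccc(OC)c12 | intermediate (not isolated)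
11 | (4S)-6-(benzeneseleninyl)-4-(4,5-dimethoxynaphthalen-1-yl)-2-methoxy-2,3,4,6,7,8-hexahydro-5H-chromen-5-one | COc1cccc2c([C@@H]3CC(OC)OC4=C3C(=O)C([Se](=O)c5ccccc5)CC4)ccc(OC)c12 | intermediate (not isolated)
12 | (4S)-4-(4,5-dimethoxynaphthalen-1-yl)-2-methoxy-2,3,4,8-tetrahydro-5H-chromen-5-one | COc1cccc2c([C@@H]3CC(OC)OC4=C3C(=O)C=CC4)ccc(OC)c12 | intermediate (not isolated)
13 | (4S)-4-(4,5-dimethoxynaphthalen-1-yl)-2-methoxy-3,4-dihydro-2H-chromen-5-ol (both C2 epimers) | COc1cccc2c([C@@H]3CC(OC)Oc4cccc(O)c43)ccc(OC)c12 | intermediate
14 | (4S)-5-[(dimethylalumanyl)oxy]-4-(4,5-dimethoxynaphthalen-1-yl)-3,4-dihydrochromenylium trifluoromethanesulfonate | COc1cccc2c([C@@H]3CC=[O+]c4cccc(O[Al](C)C)c43)ccc(OC)c12.[O-]S(=O)(=O)C(F)(F)F | intermediate (not isolated)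
15 | (2R,4S)-4-(4,5-dimethoxynaphthalen-1-yl)-2-methyl-3,4-dihydro-2H-chromen-5-ol (cladonaphchrom A) | COc1cccc2c([C@@H]3C[C@@H](C)Oc4cccc(O)c43)ccc(OC)c12 | target

## Step count and least certain steps

Total step count: 6. Longest linear sequence: 6 steps (1 → 3 → 5 → 8 → 9 → 13 → 15); 4 and 6 are bought.

Step 3 (key step). The most likely failure is a slow conjugate addition, because the 4-methoxy group donates into the enal and the peri hydrogen hinders the β-carbon. Reversible (retro-Michael) addition and loss of the silyl group from the catalyst by the acidic dione would then erode the enantiomeric purity at C4. The fallback sets out from 5 and 6 and returns at 8; it raises the enal to the acyl oxidation level instead of activating it as an iminium ion. A chiral aminoindanol-derived N-mesityl triazolium carbene precatalyst (enantiomer chosen to give 4S), 3,3′,5,5′-tetra-tert-butyldiphenoquinone as oxidant and Cs2CO3 in THF would turn 5 into an α,β-unsaturated acyl azolium. Compound 6 adds to its β-carbon and lactonizes to the enol lactone (4S)-4-(4,5-dimethoxynaphthalen-1-yl)-3,4,7,8-tetrahydro-2H-chromene-2,5(6H)-dione F1, which cannot revert. Half-reduction of the lactone carbonyl with i-Bu2AlH (1.1 equiv, CH2Cl2, −78 °C) would then give 8.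

Step 6. Three processes threaten it: ionization at the endocyclic C2–O1 bond (ring opening, then methylation of an acyclic ion), intramolecular Friedel–Crafts capture of the oxocarbenium ion by the activated peri position C8′, and incomplete facial selectivity. The fallback sets out from 13 and returns at 15; it closes O1–C2 by an SN2 reaction instead of passing through a cation. Hydrolysis (1 M HCl, THF) would give the lactol (4S)-4-(4,5-dimethoxynaphthalen-1-yl)-3,4-dihydro-2H-chromene-2,5-diol F2. Excess MeMgBr (THF, 0 °C) would add to its open hydroxy-aldehyde form and give 2-[(1S)-1-(4,5-dimethoxynaphthalen-1-yl)-3-hydroxybutyl]benzene-1,3-diol F3 as two carbinol epimers. Mitsunobu cyclization (PPh3, diisopropyl azodicarboxylate, THF) proceeds with inversion and either of the two equivalent phenols can close the ring. The (3S) epimer would give 15 and the (3R) epimer the cis isomer (2S,4S)-4-(4,5-dimethoxynaphthalen-1-yl)-2-methyl-3,4-dihydro-2H-chromen-5-ol F4, to be removed by chromatography. This route is not stereoselective at C2 but uses only robust reactions.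

Step 5. The likely failures are oxidation or selenenylation of the newly formed electron-rich phenol and of the naphthalene by selenium by-products during the oxidative stage, and leakage of the enolization to the γ-position (C8). The fallback sets out from 9 and returns at 13 without any enolate or selenium chemistry. It is a catalytic aerobic dehydrogenation: Pd(OCOCF3)2 (5 mol %), 2-(dimethylamino)pyridine (10 mol %), TsOH (20 mol %), O2 (1 atm), DMSO, 80 °C. A divalent palladium enolate forms at C6, β-hydride elimination gives 12, which tautomerizes, and oxygen reoxidizes the metal. Because the medium is acidic, partial loss of the methyl acetal is expected; the crude product would be re-exposed to MeOH/PPTS to restore 13. This fallback makes no compound outside the compound list (F0).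

Step 2. The likely failures are a second olefination of the product enal, which is a better electrophile than the electron-rich aldehyde 3, and a sluggish first olefination. The fallback sets out from 3 and returns at 5; it homologates at the ester oxidation level, where over-reaction is impossible. A Horner–Wadsworth–Emmons reaction (triethyl phosphonoacetate, NaH, THF) would give ethyl (2E)-3-(4,5-dimethoxynaphthalen-1-yl)prop-2-enoate F5. Reduction with i-Bu2AlH (CH2Cl2, −78 °C) would give (2E)-3-(4,5-dimethoxynaphthalen-1-yl)prop-2-en-1-ol F6. Allylic oxidation with MnO2 (CH2Cl2, rt) would give 5.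

## Further compounds

F1 | step 3 | (4S)-4-(4,5-dimethoxynaphthalen-1-yl)-3,4,7,8-tetrahydro-2H-chromene-2,5(6H)-dione | COc1cccc2c([C@@H]3CC(=O)OC4=C3C(=O)CCC4)ccc(OC)c12
F2 | step 6 | (4S)-4-(4,5-dimethoxynaphthalen-1-yl)-3,4-dihydro-2H-chromene-2,5-diol (both C2 epimers) | COc1cccc2c([C@@H]3CC(O)Oc4cccc(O)c43)ccc(OC)c12
F3 | step 6 | 2-[(1S)-1-(4,5-dimethoxynaphthalen-1-yl)-3-hydroxybutyl]benzene-1,3-diol (both C3 epimers) | COc1cccc2c([C@H](CC(C)O)c3c(O)cccc3O)ccc(OC)c12
F4 | step 6 | (2S,4S)-4-(4,5-dimethoxynaphthalen-1-yl)-2-methyl-3,4-dihydro-2H-chromen-5-ol | COc1cccc2c([C@@H]3C[C@H](C)Oc4cccc(O)c43)ccc(OC)c12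
F0 | step 5 | none | none
F5 | step 2 | ethyl (2E)-3-(4,5-dimethoxynaphthalen-1-yl)prop-2-enoate | CCOC(=O)/C=C/c1ccc(OC)c2c(OC)cccc12
F6 | step 2 | (2E)-3-(4,5-dimethoxynaphthalen-1-yl)prop-2-en-1-ol | OC/C=C/c1ccc(OC)c2c(OC)cccc12
A1 | alternative 1 | 4-ethenyl-1,8-dimethoxynaphthalene | COc1cccc2c(C=C)ccc(OC)c12
A2 | alternative 1 | 2-iodo-1,3-bis(methoxymethoxy)benzene | COCOc1cccc(OCOC)c1I
A3 | alternative 1 | 2-oxopropanoic acid | CC(=O)C(=O)O
A4 | alternative 1 | (4S)-4-[2,6-bis(methoxymethoxy)phenyl]-4-(4,5-dimethoxynaphthalen-1-yl)butan-2-one | COc1cccc2c([C@H](CC(C)=O)c3c(OCOC)cccc3OCOC)ccc(OC)c12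
A5 | alternative 2 | 2-iodo-3-methoxyphenyl trifluoromethanesulfonate | COc1cccc(OS(=O)(=O)C(F)(F)F)c1I
A6 | alternative 2 | tert-butyl({(3E)-4-[(2R,4S)-5-(benzyloxy)-2-methyl-3,4-dihydro-2H-chromen-4-yl]-1-methoxybuta-1,3-dien-1-yl}oxy)dimethylsilane | COC(O[Si](C)(C)C(C)(C)C)=C/C=C/[C@@H]1C[C@@H](C)Oc2cccc(OCc3ccccc3)c21
A7 | alternative 2 | 4-[(2R,4S)-5-(benzyloxy)-2-methyl-3,4-dihydro-2H-chromen-4-yl]-8-methoxynaphthalen-1-ol | Oc1ccc([C@@H]3C[C@@H](C)Oc4cccc(OCc5ccccc5)c43)c2cccc(OC)c12
A8 | alternative 3 | 2-[(4,5-dimethoxynaphthalen-1-yl)(hydroxy)methyl]benzene-1,3-diol | COc1cccc2c(C(O)c3c(O)cccc3O)ccc(OC)c12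
A9 | alternative 3 | ethoxyethene | C=COCC
A10 | alternative 3 | 6-[(4,5-dimethoxynaphthalen-1-yl)methylidene]-5-hydroxycyclohexa-2,4-dien-1-one | COc1cccc2c(C=C3C(=O)C=CC=C3O)ccc(OC)c12
A11 | alternative 3 | (2R,4S)-4-(4,5-dimethoxynaphthalen-1-yl)-2-ethoxy-3,4-dihydro-2H-chromen-5-ol | COc1cccc2c([C@@H]3C[C@H](OCC)Oc4cccc(O)c43)ccc(OC)c12
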